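**Strategy.** The ten-membered ring is traced back to a six-membered template by reconnecting C3 to C8. Ring C3–C8 is then a carvone skeleton (C4 methyl para to the C7 side chain) and C9–C10–C1–C2 is a four-carbon insert. An anionic oxy-Cope rearrangement of the trans-3-vinyl-8-(E)-propenyl cyclohexanol 17, which carries C4–C7 as a bis-acetonide, forms C1–C10 while C3–C8 breaks. One operation therefore delivers the cyclodecane and the remote C10 centre. The template centres come from (S)-carvone (C7) by nucleophilic epoxidation, selenium-mediated epoxide transposition, directed epoxidation and trans-diaxial hydrolysis. The C3 oxygen is removed afterwards and O6 is angeloylated last.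

Key step: step 10

Convention: locants follow the target (ring C1–C10; C6 angelate carbinol, C7 bears C11 = CMe2OH carbon, C10 = CHMe, C4 = CMeOH). In the template ring C3–C8, α is the face carrying the C7 side chain and β the opposite face. In this numbering the target is 4R,5S,6R,7R,10S, and (S)-carvone is the enantiomer whose centre becomes C7.

Assumption: the C3 carbinols 3–6 and 22–23 are carried as C3 epimer mixtures (their SMILES leave C3 undefined), because C3 is reoxidized in step 3 and deoxygenated in step 13.

**Step 1**
Reactants: 1 (S)-carvone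
Product: 2 (1S,4S,6S)-1-methyl-4-(prop-1-en-2-yl)-7-oxabicyclo[4.1.0]heptan-2-one (carvone 4β,5β-oxide)
Conditions: 30% aq. H2O2, NaOH (cat.), MeOH, 0 °C
Reagents that add atoms: hydrogen peroxide, OO
Why: Weitz–Scheffer nucleophilic epoxidation of the enone, in which hydroperoxide adds axially to C5 anti to the C7 isopropenyl group and the enolate closes on the same face, so that O4 and O5 are both set β (trans to the C7 substituent).

**Step 2**
Reactants: 2 carvone 4β,5β-oxide
Product: 6 4α-methyl-7α-(prop-1-en-2-yl)cyclohex-5-ene-3,4β-diol (C3 epimers), via epoxy alcohol 3 (not isolated), via hydroxy selenide 4 (not isolated), via selenoxide 5 (not isolated)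
Conditions: NaBH4, EtOH, 0 °C; then PhSeSePh, NaBH4, reflux; then THF, 30% aq. H2O2, 0 °C to rt
Reagents that add atoms: none
Why: Borohydride first reduces the ketone, which would otherwise divert the selenolate to reductive cleavage of the C4–O bond; organoselenium epoxide-to-allylic-alcohol transposition then follows, PhSe− opening the epoxide by SN2 at the secondary C5 (not the trans-diaxial mode here, hence the prolonged heating) and the selenoxide eliminating syn toward C6, the only neighbour with hydrogens, so that the C4–O bond from step 1 is never broken and O4 stays β.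

**Step 3**
Reactants: 6 cyclohex-5-ene-3,4β-diol
Product: 7 (2S,5R)-2-hydroxy-2-methyl-5-(prop-1-en-2-yl)cyclohex-3-en-1-one (4β-hydroxy ketol)
Conditions: Dess–Martin periodinane, CH2Cl2, 0 °C to rt
Reagents that add atoms: none
Why: Dess–Martin oxidation of the secondary C3 alcohol in the presence of the tertiary allylic C4 alcohol, which cannot be oxidized; the β,γ-unsaturated ketone cannot slip into conjugation because C4 carries no hydrogen.

**Step 4**
Reactants: 7 4β-hydroxy ketol
Product: 9 4β,5β,6α-trihydroxy-4α-methyl-7α-(prop-1-en-2-yl)cyclohexan-3-one, via epoxy ketol 8 (not isolated)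
Conditions: VO(acac)2 (cat.), t-BuOOH, CH2Cl2, 0 °C to rt; Me2S; then THF–H2O, HClO4 (cat.), 0 °C to rt
Reagents that add atoms: tert-butyl hydroperoxide, CC(C)(C)OO; water, O
Why: Hydroxyl-directed vanadium-catalysed epoxidation places the epoxide on C5=C6 syn to the C4 hydroxyl (β face, also the face away from the C7 group) and spares the isopropenyl group; acid-catalysed hydrolysis then follows the Fürst–Plattner trans-diaxial course with water entering at C6 from the α face, the carbon remote from the electron-poor C4, which sets O5 β and O6 α.

**Step 5**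
Reactants: 9 trihydroxy ketone
Product: 10 4β,5β,6α-trihydroxy-7α-(2-hydroxypropan-2-yl)-4α-methylcyclohexan-3-one
Conditions: Co(acac)2 (cat.), PhSiH3, O2 (1 atm), THF–i-PrOH, rt; aq. Na2S2O3
Reagents that add atoms: dioxygen, O=O
Why: Mukaiyama hydration (cobalt-catalysed hydrogen-atom transfer to the 1,1-disubstituted alkene, then O2 trapping of the tertiary radical) gives the Markovnikov alcohol at C11 under neutral conditions that tolerate the ketone and free hydroxyls; it is placed after the epoxide opening so that no free C11 hydroxyl can attack the epoxide, and it creates no stereocentre.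

**Step 6**
Reactants: 10 tetrahydroxy ketone
Product: 11 4,5-O:6,11-O-diisopropylidene derivative of 10 (template ketone bis-acetonide)
Conditions: 2-methoxypropene, CSA (cat.), CH2Cl2, 0 °C to rt
Reagents that add atoms: 2-methoxypropene, COC(C)=C
Why: Acid-catalysed acetal formation, in which O5 and O6 are trans-diaxial and cannot be bridged, so only the cis O4/O5 pair (dioxolane) and the 1,3-related O6/O11 pair (dioxane) can close; a single bis-acetonide is expected and all four hydroxyls are masked in one operation.

**Step 7**
Reactants: 11 template ketone bis-acetonide; 12 allyl bromide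
Product: 14 8β-allyl template ketone bis-acetonide, via lithium enolate 13 (not isolated)
Conditions: LiN(i-Pr)2, THF, −78 °C; allyl bromide, DMPU, −78 to −20 °C
Reagents that add atoms: allyl bromide (12), C=CCBr
Why: Kinetic enolate alkylation, in which C8 is the only enolizable position because C4 is fully substituted and the electrophile approaches anti to the adjacent C7 substituent and its fused dioxane, giving the 7,8-trans (8β, equatorial) allyl ketone, which is also the more stable C8 epimer.

**Step 8**
Reactants: 14 8β-allyl ketone; 15 vinylmagnesium bromide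
Product: 16 8β-allyl-3α-vinyl-3β-hydroxy template bis-acetonide
Conditions: CH2=CHMgBr, THF, −78 to 0 °C; aq. NH4Cl
Reagents that add atoms: vinylmagnesium bromide (15), C=C[Mg]Br
Why: Grignard 1,2-addition under chelation and steric control, in which the axial (β) trajectory is blocked by the axial C5 oxygen of the dioxolane and magnesium held between the carbonyl and the equatorial O4 guides the vinyl group in equatorially on the α face, trans to O4 and to the 8β-allyl group, which creates C3 with OH β.

**Step 9**
Reactants: 16 allyl vinyl carbinol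
Product: 17 8β-[(E)-prop-1-enyl]-3α-vinyl-3β-hydroxy template bis-acetonide (oxy-Cope precursor)
Conditions: RuHCl(CO)(PPh3)3 (cat.), toluene, 80 °C
Reagents that add atoms: none
Why: Ruthenium hydride alkene isomerization (hydrometalation then β-hydride elimination) moves the terminal double bond one position to the (E)-propenyl group, E being favoured because a Z-methyl would press against the substituted ring, while the vinyl carbinol cannot migrate since C3 bears no hydrogen; running it after the Grignard step avoids a β,γ-unsaturated ketone that could conjugate or epimerize at C8.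

**Step 10**
Reactants: 17 oxy-Cope precursor
Product: 20 (E)-cyclodec-8-en-3-one bis-acetonide, via potassium alkoxide 18 (not isolated), via potassium enolate 19 (not isolated)
Conditions: KH, 18-crown-6, THF, 0 °C to rt; then aq. NH4Cl, −78 °C
Reagents that add atoms: none
Why: KH deprotonates the tertiary C3 carbinol and the crown-separated potassium alkoxide 18 undergoes a concerted [3,3] sigmatropic shift of the 1,5-diene C1=C2–C3–C8–C9=C10, forming C1–C10 as C3–C8 breaks and giving enolate 19, which is protonated to 20. The closest known reaction type is the anionic oxy-Cope ring expansion of trans-1,2-dialkenylcyclohexanols to (E)-cyclodec-5-enones. The ten-membered ring is not closed end to end but arises by four-atom ring expansion through a six-centre chair transition state, and enolate formation makes the step irreversible. C10 is set by that chair: vinyl and propenyl are trans-diequatorial on the rigid bis-acetonide chair, the (E)-propenyl methyl sits pseudo-equatorial, and bonding of C1 to the exposed face of C10 should give the 10S centre together with the E-C8=C9 alkene. The step needs chair over boat and a concerted over a dissociative course; the 3,8-trans diequatorial arrangement from steps 7 and 8 and the E geometry from step 9 secure the first, the unstabilized allyl fragment the second.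

**Step 11**
Reactants: 20 cyclodecenone bis-acetonide
Product: 22 cyclodecan-3-ol bis-acetonide (C3 epimers), via saturated ketone 21 (not isolated)
Conditions: H2 (1 atm), PtO2, EtOAc, rt; filter; then NaBH4, MeOH, 0 °C
Reagents that add atoms: none
Why: Heterogeneous hydrogenation of the strained E-alkene over platinum, chosen over palladium to avoid double-bond migration through the allylic C7 and C10 centres, followed by borohydride reduction of the ketone; the configuration of the new C3 carbinol is irrelevant because C3 becomes CH2 in step 13.

**Step 12**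
Reactants: 22 cyclodecan-3-ol bis-acetonide
Product: 23 O-(C3) imidazole-1-carbothioate of 22
Conditions: 1,1'-thiocarbonyldiimidazole, DMAP (cat.), ClCH2CH2Cl, 70 °C
Reagents that add atoms: 1,1'-thiocarbonyldiimidazole, S=C(n1ccnc1)n1ccnc1
Why: Thioacylation of the hindered secondary alcohol (first half of a Barton–McCombie deoxygenation), which needs no strong base and leaves both acetonides untouched.

**Step 13**
Reactants: 23 imidazole-1-carbothioate
Product: 24 3-deoxy bis-acetonide (C3 = CH2)
Conditions: Bu3SnH, AIBN (cat.), toluene, 100 °C
Reagents that add atoms: none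
Why: Barton–McCombie radical deoxygenation, in which the stannyl radical adds to the thiocarbonyl, the C3–O bond fragments to a secondary radical and Bu3SnH reduces it faster than any transannular hydrogen shift, removing the template oxygen without touching a stereocentre.

**Step 14**
Reactants: 24 3-deoxy bis-acetonide
Product: 25 4,5-O-isopropylidene 6,11-diol
Conditions: AcOH–THF–H2O (3:1:1), rt
Reagents that add atoms: none
Why: Selective acid hydrolysis of an acetonide: the O6/O11 dioxane is a 2,2,4,4-tetramethyl-1,3-dioxane strained by a syn-diaxial methyl pair and should be cleaved well before the cis-fused O4/O5 dioxolane, freeing only the C6 and C11 hydroxyls.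

**Step 15**
Reactants: 25 4,5-O-isopropylidene 6,11-diol; 26 angelic acid
Product: 28 6-O-angeloyl 4,5-O-isopropylidene derivative, via mixed anhydride 27 (not isolated)
Conditions: 26, 2,4,6-Cl3C6H2COCl, Et3N, toluene, rt; then 25, 80 °C
Reagents that add atoms: angelic acid (26), C/C=C(/C)C(=O)O
Why: Yamaguchi-type mixed anhydride esterification run without a nucleophilic catalyst, in which the alcohol attacks the unhindered angeloyl carbonyl of 27, only the secondary C6 hydroxyl reacts while the tertiary C11 hydroxyl stays free, and Z-to-E isomerization to the tiglate is avoided.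

**Step 16**
Reactants: 28 6-O-angeloyl 4,5-O-isopropylidene derivative
Product: 29 CNP0130723.1 (target)
Conditions: 1 M aq. HCl, THF, rt
Reagents that add atoms: none
Why: Acid-catalysed acetonide hydrolysis under mild aqueous conditions; dilute acid leaves the angelate intact and, unlike base, should not promote O6-to-O5 acyl migration or Z/E isomerization.

**Compound list**

1 | (S)-carvone | CC1=CC[C@H](C(C)=C)CC1=O | starting material
2 | (1S,4S,6S)-1-methyl-4-(prop-1-en-2-yl)-7-oxabicyclo[4.1.0]heptan-2-one (carvone 4β,5β-oxide) | O=C1[C@@]2(C)O[C@H]2C[C@H](C(C)=C)C1 | intermediate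
3 | 4β,5β-epoxy-4α-methyl-7α-(prop-1-en-2-yl)cyclohexan-3-ol (C3 epimers) | OC1[C@@]2(C)O[C@H]2C[C@H](C(C)=C)C1 | intermediate
4 | 4α-methyl-5α-(phenylselanyl)-7α-(prop-1-en-2-yl)cyclohexane-3,4β-diol | OC1[C@@](C)(O)[C@H]([Se]c2ccccc2)C[C@H](C(C)=C)C1 | intermediate
5 | selenoxide of 4 (5α-phenylseleninyl) | OC1[C@@](C)(O)[C@H]([Se](=O)c2ccccc2)C[C@H](C(C)=C)C1 | intermediate
6 | 4α-methyl-7α-(prop-1-en-2-yl)cyclohex-5-ene-3,4β-diol (C3 epimers) | OC1[C@@](C)(O)C=C[C@H](C(C)=C)C1 | intermediate
7 | (2S,5R)-2-hydroxy-2-methyl-5-(prop-1-en-2-yl)cyclohex-3-en-1-one | O=C1[C@@](C)(O)C=C[C@H](C(C)=C)C1 | intermediate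
8 | 5β,6β-epoxide of 7 | O=C1[C@@](C)(O)[C@H]2O[C@H]2[C@H](C(C)=C)C1 | intermediate
9 | 4β,5β,6α-trihydroxy-4α-methyl-7α-(prop-1-en-2-yl)cyclohexan-3-one | O=C1[C@@](C)(O)[C@@H](O)[C@H](O)[C@H](C(C)=C)C1 | intermediate
10 | 4β,5β,6α-trihydroxy-7α-(2-hydroxypropan-2-yl)-4α-methylcyclohexan-3-one | O=C1[C@@](C)(O)[C@@H](O)[C@H](O)[C@H](C(C)(C)O)C1 | intermediate
11 | template ketone bis-acetonide (4,5-O:6,11-O-diisopropylidene) | CC1(C)O[C@@H]2[C@H](C(C)(C)O1)CC(=O)[C@@]3(C)OC(C)(C)O[C@@H]23 | intermediate
12 | allyl bromide | C=CCBr | starting material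
13 | lithium enolate of 11 (C3=C8) | CC1(C)O[C@@H]2[C@H](C(C)(C)O1)C=C([O-])[C@@]3(C)OC(C)(C)O[C@@H]23.[Li+] | intermediate
14 | 8β-allyl template ketone bis-acetonide | CC1(C)O[C@@H]2[C@H](C(C)(C)O1)[C@@H](CC=C)C(=O)[C@@]3(C)OC(C)(C)O[C@@H]23 | intermediate
15 | vinylmagnesium bromide | C=C[Mg]Br | starting material
16 | 8β-allyl-3α-vinyl-3β-hydroxy template bis-acetonide | CC1(C)O[C@@H]2[C@H](C(C)(C)O1)[C@@H](CC=C)[C@](O)(C=C)[C@@]3(C)OC(C)(C)O[C@@H]23 | intermediate
17 | 8β-[(E)-prop-1-enyl]-3α-vinyl-3β-hydroxy template bis-acetonide (oxy-Cope precursor) | CC1(C)O[C@@H]2[C@H](C(C)(C)O1)[C@@H](/C=C/C)[C@](O)(C=C)[C@@]3(C)OC(C)(C)O[C@@H]23 | intermediate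
18 | potassium alkoxide of 17 | CC1(C)O[C@@H]2[C@H](C(C)(C)O1)[C@@H](/C=C/C)[C@]([O-])(C=C)[C@@]3(C)OC(C)(C)O[C@@H]23.[K+] | intermediate
19 | potassium enolate of 20 (C2=C3) | CC1(C)O[C@@H]2[C@H](C(C)(C)O1)/C=C/[C@@H](C)C/C=C(\[O-])[C@@]3(C)OC(C)(C)O[C@@H]23.[K+] | intermediate
20 | (E)-cyclodec-8-en-3-one bis-acetonide (10S) | CC1(C)O[C@@H]2[C@H](C(C)(C)O1)/C=C/[C@@H](C)CCC(=O)[C@@]3(C)OC(C)(C)O[C@@H]23 | intermediate
21 | cyclodecan-3-one bis-acetonide | CC1(C)O[C@@H]2[C@H](C(C)(C)O1)CC[C@@H](C)CCC(=O)[C@@]3(C)OC(C)(C)O[C@@H]23 | intermediate
22 | cyclodecan-3-ol bis-acetonide (C3 epimers) | CC1(C)O[C@@H]2[C@H](C(C)(C)O1)CC[C@@H](C)CCC(O)[C@@]3(C)OC(C)(C)O[C@@H]23 | intermediate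
23 | O-(C3) imidazole-1-carbothioate of 22 | CC1(C)O[C@@H]2[C@H](C(C)(C)O1)CC[C@@H](C)CCC(OC(=S)n4ccnc4)[C@@]3(C)OC(C)(C)O[C@@H]23 | intermediate
24 | 3-deoxy bis-acetonide | CC1(C)O[C@@H]2[C@H](C(C)(C)O1)CC[C@@H](C)CCC[C@@]3(C)OC(C)(C)O[C@@H]23 | intermediate
25 | 4,5-O-isopropylidene 6,11-diol | O[C@@H]1[C@H](C(C)(C)O)CC[C@@H](C)CCC[C@@]2(C)OC(C)(C)O[C@@H]12 | intermediate
26 | angelic acid, (Z)-2-methylbut-2-enoic acid | C/C=C(/C)C(=O)O | starting material
27 | angelic 2,4,6-trichlorobenzoic anhydride | C/C=C(/C)C(=O)OC(=O)c1c(Cl)cc(Cl)cc1Cl | intermediate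
28 | 6-O-angeloyl 4,5-O-isopropylidene derivative | C/C=C(/C)C(=O)O[C@@H]1[C@H](C(C)(C)O)CC[C@@H](C)CCC[C@@]2(C)OC(C)(C)O[C@@H]12 | intermediate
29 | CNP0130723.1 | C/C=C(/C)C(=O)O[C@@H]1[C@H](C(C)(C)O)CC[C@@H](C)CCC[C@@](C)(O)[C@H]1O | target

**Totals.** Total step count: 16. Longest linear sequence: 16 steps, from (S)-carvone 1 to 29; the other starting materials (12, 15, 26) are used as bought.

**Steps most likely to fail**

1. Step 10 (key step). The alkoxide may fragment into an allyl anion and an enone and recombine, or react through a boat, so that the transfer of chirality to C10 is eroded. The rearrangement may also stall because the C3 oxyanion is axial. The fallback is the neutral thermal oxy-Cope rearrangement. It sets out from 17, which would be heated without base (degassed 1,2-dichlorobenzene, sealed tube, about 200 °C). The same chair shift should give the ten-membered dienol bis-acetonide F1, which tautomerizes to ketone 20, where the route is rejoined.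

2. Step 2. Opening of the epoxide at C5 is slow, since it lies next to the quaternary C4 and has no trans-diaxial pathway, so selenium adducts of the alkenes or over-oxidation may take over before elimination. The fallback is a deconjugative α-hydroxylation that sets out from 1. KOt-Bu in THF/t-BuOH would convert (S)-carvone into its extended potassium dienolate F2, which would be hydroxylated at C4 with 2-(phenylsulfonyl)-3-phenyloxaziridine at low temperature. Ketol 7 would then have to be separated from its C4 epimer, because the remote C7 centre gives little facial bias. The route is rejoined at 7 and steps 1 to 3 are bypassed.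

3. Step 4. The α-ketol may interfere with the vanadium catalyst. The epoxy ketol may also open the wrong way under acid, by attack at C5, participation of the C3 carbonyl, or a semipinacol shift. The fallback epoxidizes before oxidizing and replaces hydrolysis by a templated carboxylate opening. It sets out from 6: VO(acac)2/t-BuOOH would give the 5β,6β-epoxy diol F3, and Dess–Martin oxidation would give epoxy ketol 8, now isolated. Ti(Oi-Pr)4 with benzoic acid would deliver the carboxylate to C6, the epoxide carbon remote from the coordinating C4 hydroxyl, giving the 6α-benzoate of the triol ketone F4. K2CO3 in MeOH would remove the benzoate and the route is rejoined at 9.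

**Further compounds**

F1 | step 10 | ten-membered 2,8-dien-3-ol bis-acetonide (enol of 20) | CC1(C)O[C@@H]2[C@H](C(C)(C)O1)/C=C/[C@@H](C)C/C=C(\O)[C@@]3(C)OC(C)(C)O[C@@H]23
F2 | step 2 | extended potassium dienolate of (S)-carvone | CC1=C([O-])C[C@@H](C(C)=C)C=C1.[K+]
F3 | step 4 | 5β,6β-epoxy-4α-methyl-7α-(prop-1-en-2-yl)cyclohexane-3,4β-diol (C3 epimers) | OC1[C@@](C)(O)[C@H]2O[C@H]2[C@H](C(C)=C)C1
F4 | step 4 | 6α-benzoyloxy-4β,5β-dihydroxy-4α-methyl-7α-(prop-1-en-2-yl)cyclohexan-3-one | O=C1[C@@](C)(O)[C@@H](O)[C@H](OC(=O)c2ccccc2)[C@H](C(C)=C)C1
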